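What does this flask hold at the asked time: has anything stopped it, and how much target has formed?

substrate 0.27 M; reagent 0.800 equiv; free catalyst 0.05 mol%; second catalyst 0.2 mol%; time 8.0 min

    substrate + free catalyst ⇌ free catalyst + intermediate (K1 = 2.6, k1 = 87 M⁻¹ s⁻¹)
    reagent + second catalyst + intermediate → second catalyst + target (k2 = 39 M⁻² s⁻¹)

1. at 8.0 min, what has stopped the reaction, if anything has (forward and back rates have come level / the reagent has run out first / it is still moving / all of the substrate has reacted / no working catalyst is left)
2. amount of target at 8.0 min, in percent of the substrate charged

- the reaction counts as stopped when no species that holds the substrate changes by six tenths of a point or more over the second half of the time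
- run time (flask): 8.0 min

Two chemists dispute this flask. The first uses a pseudo-first-order clock: with the reagent held as charged, intermediate has a half-life of 2.5 min by the second step, and the time allowed is 3.15 such half-lives. That chemist runs this clock on the cap of 80.0 % target that the charges allow, with the reagent as limiting reagent, so 11.3 % of the cap stays unmade; the chemist answers that the reagent has run out first and claims 71.0 % target.

The second chemist, whose side I take, objects that [reagent] falls during the run and slows the second step. The first step relaxes in 1.02 min, shorter than the time allowed, so after that lag I take the pool [substrate] + [intermediate] as split by K1, with 72.2 % of it intermediate. Pool and reagent then lose equal amounts, and integrating the rate from the end of the lag gives 0.344. This is the gap exponent: the logarithm of the fraction of pool left over the fraction of reagent left, equal to k2 [second catalyst] times the intermediate share, times the difference of the charged concentrations, times the time after the lag. That difference is 0.0540 M, so the ratio reaches 1.41. Solving it with the charges gives my figure, 53.8 % target, with 32.8 % of the reagent left and the flask still moving.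

The forecast, on the second side, says it is still moving and gives 51 %, holding that “the intermediate pre-equilibrates in about a minute and then drains slowly as the reagent is consumed”. My figure stands above it.

The simulation answers "it is still moving", with 52.6 % target, which is the second chemist's outcome. At 8.00 min this flask holds 14.3 % substrate, 33.1 % intermediate and 34.3 % of its reagent, so the logarithm of pool left over reagent left reads 0.323, against the gap exponent of 0.344. The first chemist's ending belongs to the longer run: at 80.0 min this flask has 0.431 % of its reagent left and 79.7 % target.

In a neighbour flask like this one but with 0.08 mol% of second catalyst, the gap exponent falls with that loading to 0.137, which gives 33.9 % target. The simulated neighbour flask gives 33.4 %, and its logarithm of pool left over reagent left reads 0.134. That neighbour flask ends with more intermediate than target: its intermediate stands at 47.1 %.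

The numbers of this flask come from no measurement; the run is a simulation.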